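Which set-up ends with the highest share of target among target and isomer of the product together, with target counted alongside its idle adduct?

| flask | substrate | partner | time | remark |
|---|---|---|---|---|
| green | 5.0 mM (fed, over 40.0 s) | 2.00 equiv | 80 s | all but substrate at the start; substrate goes in evenly over 40.0 s, the run ends at 80 s |
| grey | 5.0 mM | 2.00 equiv | 80 s | everything together in a closed stirred flask, run for 80 s |
| amber | 5.0 mM | 2.00 equiv |  | one stirred flow tank at steady state, fed with the mixture as stated, mean residence time 80 s |
| blue | 5.0 mM | 2.00 equiv (fed, over 40.0 s) | 80 s | all but partner at the start; partner goes in evenly over 40.0 s, the run ends at 80 s |

    substrate + partner → target (k1 = 3.7 L mol⁻¹ s⁻¹)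
    2 partner → side product (k2 = 4.0 L mol⁻¹ s⁻¹)
    partner + target ⇌ idle adduct, settled at all times (K3 = 190 L mol⁻¹)
    partner → decomposed reagent (k4 = 0.0046 s⁻¹)
    target ⇌ isomer of the product (K5 = 13, k5 = 0.015 s⁻¹)

- the set-up with the highest share of target in all that became target or isomer of the product, at the outlet or at the end ("none" if the first two lie within 2 percentage points) (green / grey / amber / blue / none)
- share of target in all that became target or isomer of the product, at the outlet or at the end, green
- share of target in all that became target or isomer of the product, at the outlet or at the end, grey
- share of target in all that became target or isomer of the product, at the outlet or at the end, amber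
- share of target in all that became target or isomer of the product, at the outlet or at the end, blue

- target is meant together with its idle adduct
- two of one species on the left: rate k times its square, two consumed each time
- the stated concentrations are those of everything mixed, before any reaction; amounts are the same in each set-up
- the feed brings no volume worth counting
- run time (green): 80 s

Two of us argue from one shared rule. With no partner to bind it, the pair drifts towards a target share of 7.14 %, and the clock of that drift is the relaxation rate of free target and isomer of the product, forward and back together: 0.0162 s⁻¹.

The first of us reads age off this clock. In green and blue, one reagent rises against the other's fall, so target is taken as born at mid-run and is 40.0 s old. In grey it is born about one substrate half-life in, 18.7 s with partner as charged, so it is 61.3 s old. That view gives 55.7 % for both green and blue, a tie, and 41.5 % for grey.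

I hold the second view: bound target does not isomerise, so the clock is slowed by the factor one plus the adduct constant times c_partner. I replace c_partner by its mean over target's life, taken from second-order loss to side product. Green's mean is 1.77 mM, and grey's is 2.22 mM. Blue's feed balances that loss near 5.59 mM, which gives a mean of 3.21 mM.

My shares are 64.4 % for green, 53.4 % for grey and 69.3 % for blue. For green, the free fraction at the mean partner is 0.748, against 0.742 averaged from the window's ends, so taking the mean costs little. My curve has one partner loss, so I expect these shares to stand high.

The forecast sides with me: blue, with 60.5 % for green, 52 % for grey, 57.4 % for amber and 63.7 % for blue, because “a higher late free partner gives a higher share”.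

The simulation gives blue: 60.8 % for green, 52.8 % for grey, 57.3 % for amber and 64.5 % for blue, so blue stands 3.7 percentage points above green.

By 40.0 s, green held 16.3 % of its partner and 3.56 % of idle adduct, while blue held 41.3 % and 13.0 %. Isomerisation then ran on to 80.0 s, reaching 11.4 % of isomer in green and 18.8 % in blue, with 6.2 % and 13 % of partner left. Age keeps its region where partner ends alike: green, with 6.2 % left, stands above grey, with 7.4 % left.

Green read at 180 s has 1.2 % of its partner left, so the bare clock from 60.8 % gives 17.8 %. The flask reads 24.1 %, while substrate fell from 71 % to 64 %.

The numbers of this flask stand for no real mixture.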